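The earlier runs and the new flask are calculated for an exercise; scatter was added.

- Eta and alpha, the two earlier runs, charge 0.22 M and 1.8 M of substrate; four new flasks are to be read at the end of their time.

| flask | substrate | remark | time |
|---|---|---|---|
| eta | 0.22 M | run made earlier |  |
| alpha | 1.8 M | run made earlier |  |
| maple | 0.15 M |  | 3.0 min |
| ash | 0.30 M |  | 3.0 min |
| cedar | 0.60 M |  | 3.0 min |
| oak | 1.2 M |  | 3.0 min |

| run | time / s | product / % | substrate / % |
|---|---|---|---|
| eta | 20.0 | 3.0 | 0.9 |
| eta | 40.0 | 12.4 | 0 |
| eta | 60.0 | 22.3 | 0 |
| eta | 80.0 | 33.9 | 0.1 |
| eta | 120 | 55.1 | 0 |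
| alpha | 20.0 | 2.9 | 0 |
| alpha | 40.0 | 11.2 | 0 |
| alpha | 60.0 | 22.3 | 0 |
| alpha | 80.0 | 34.8 | 0 |
| alpha | 120 | 53.4 | 0 |

(readings scatter by 1 percentage point)

- [product] at the end for maple, ash, cedar, oak, in this order
- how the row runs (hardly changes / rises, then falls / falls all the way / rises all the way / falls, then rises)

- the analysis behind the earlier runs scatters by 1 percentage point, standard deviation
- "hardly changes" means that all values lie within two and a half points (for a concentration: within two and a half percent of the largest)

- At 20.0 s, eta shows substrate at 0.9% and product at 3.0%, so nearly all of the charge stands in unmeasured forms.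
- The curve of product opens with a flat start, an induction period: eta gains 3.0% in its first interval, but 12 percentage points between 60.0 s and 80.0 s, as read a faster climb than in the stretches on either side.
- Eta and alpha differ in charge by a factor of 8.18, yet both read 22.3% at 60.0 s, so one percent curve is carried to the new flasks, although maple starts a little lower than eta.
- My own reckoning replaces the hidden path by two equal first-order steps with the same mean. With x as time over step time, the share is 1 − (1 + x)e^(−x), and its steepest point lies at x = 1, where the share is 26.4%.
- That knee is crossed at 67.1 s in eta and 66.6 s in alpha, as readings. Their mean gives a step time of 66.9 s.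
- Two such steps in a row take 134 s on average from charge to product, the mean passage time.
- The curve passes the knee and bends towards the charge as its assumed level. At 3.0 min, x is 2.69, so the share is 75.0%, and maple reckons to 0.112 M and oak to 0.900 M.
- The forecast gives 0.113 M, 0.225 M, 0.45 M and 0.9 M, a row that rises all the way, from “Two equal first-order steps”.

    substrate → intermediate A (k = 0.470 s⁻¹)
    intermediate B → product (k = 0.0170 s⁻¹)
    intermediate A → intermediate B (k = 0.0140 s⁻¹)

- The flasks give 0.114 M, 0.227 M, 0.454 M and 0.909 M, a row that rises all the way. Maple holds product at 75.7% of its charge, 0.70 points above the share from the mean passage time. In maple, the half-lives by their own steps alone are unequal, 0.83 min for intermediate A and 0.68 min for intermediate B, a ratio of 1.22. For ash at 1.50 min, the same 134 s gives x = 1.35 and a share of 38.9%, and ash holds product at 39.2%.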